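## Retrosynthetic overview

1. Target ⇐ 6-O-angeloyl 8α-hydroxy-Δ9 daucane: the C10–O bond and both oxirane C–O bonds are made last by one oxovanadium relay (allylic 1,3-transposition, then hydroxyl-directed epoxidation).
2. That tertiary allylic alcohol ⇐ jaeschkeanadiol by 6α-OH-directed epoxidation, selenolate opening/selenoxide elimination, and angeloylation of the only secondary hydroxyl.
3. Jaeschkeanadiol ⇐ ring-closing metathesis (C8=C9) of a cyclopentane carrying an allyl arm on C1 and a 1-hydroxy-3-methylbut-3-enyl arm on C5.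
4. That cyclopentane ⇐ isopropyl addition (C4) and a one-pot enantioselective conjugate methylation/anti-aldol (C1, C5, C6) on 3-allylcyclopent-2-enone with 3-methylbut-3-enal.
5. Ring order: the five-membered ring is bought (3-ethoxycyclopent-2-enone), the seven-membered ring is closed by metathesis, the oxirane is formed last.

Assumption: daucane numbering is used (C1 = methyl-bearing ring-fusion carbon, C4 = isopropyl carbinol, C5 = ring-fusion CH, C6 = ester carbon, C8/C9 = oxirane, C10 = carbinol next to C1); α is the face of H-5, "trans" means H-5 and the C1 methyl lie on opposite faces, and compound numbers follow the forward steps.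

## Route

Step 1
Reactants: 1 3-ethoxycyclopent-2-en-1-one
Product: 3 3-(prop-2-en-1-yl)cyclopent-2-en-1-one, via tertiary allylic alcohol 2 (not isolated)
Conditions: allylMgBr, Et2O, 0 °C; then 1 M HCl, 0 °C, 15 min
Reagents that add atoms: allylmagnesium bromide, C=CC[Mg]Br; water, O
Why: 1,2-Grignard addition to the vinylogous ester followed by acid-promoted hydrolysis–dehydration (Stork–Danheiser transposition) gives the β-allyl enone, brief cold acid keeps the allyl double bond out of conjugation, and no stereocentre is formed.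

Step 2
Reactants: 4 3-methylbut-3-en-1-ol
Product: 5 3-methylbut-3-enal
Conditions: Dess–Martin periodinane, CH2Cl2, 0 °C; filtered through NaHCO3/silica, solution used at once
Reagents that add atoms: none
Why: Dess–Martin oxidation stops at the aldehyde under non-basic conditions that do not isomerise the β,γ-unsaturated aldehyde to the conjugated isomer, and no stereocentre is formed.

Step 3
Reactants: 3 3-(prop-2-en-1-yl)cyclopent-2-en-1-one; 5 3-methylbut-3-enal
Product: 7 (2S,3R)-2-[(1S)-1-hydroxy-3-methylbut-3-en-1-yl]-3-methyl-3-(prop-2-en-1-yl)cyclopentan-1-one, via dimethylaluminium enolate 6 (not isolated)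
Conditions: Me3Al (1.2 equiv), Cu(OTf)2 (5 mol %), chiral sulfonate-bearing NHC ligand (6 mol %, enantiomer giving the 3R centre), THF, −78 °C; then 5, −78 to −40 °C; aq. Rochelle salt
Reagents that add atoms: trimethylaluminium, C[Al](C)C
Why: Copper–NHC-catalysed enantioselective conjugate addition of Me3Al sets the quaternary C1 under ligand control, and the regiodefined aluminium enolate then adds to 5 in a Zimmerman–Traxler aldol on the face opposite the larger allyl group (sets C5) through the chair of the cyclic E-enolate (anti aldol, sets C6).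

Step 4
Reactants: 7 (2S,3R)-2-[(1S)-1-hydroxy-3-methylbut-3-en-1-yl]-3-methyl-3-(prop-2-en-1-yl)cyclopentan-1-one
Product: 8 (1R,2S,3R)-2-[(1S)-1-hydroxy-3-methylbut-3-en-1-yl]-3-methyl-1-(propan-2-yl)-3-(prop-2-en-1-yl)cyclopentan-1-ol
Conditions: iPrMgCl (3 equiv), CeCl3, THF, −78 °C
Reagents that add atoms: isopropylmagnesium chloride, CC(C)[Mg]Cl
Why: Organocerium (Imamoto) 1,2-addition suppresses enolisation and retro-aldol, and the isopropyl group enters the cyclopentanone trans to the C5 side chain (cerium chelated between the carbonyl and the C6 alkoxide), which gives the 4β tertiary alcohol.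

Step 5
Reactants: 8 (1R,2S,3R)-2-[(1S)-1-hydroxy-3-methylbut-3-en-1-yl]-3-methyl-1-(propan-2-yl)-3-(prop-2-en-1-yl)cyclopentan-1-ol
Product: 9 jaeschkeanadiol
Conditions: second-generation Grubbs catalyst (5 mol %), CH2Cl2 (0.005 M), 40 °C
Reagents that add atoms: none
Why: Ring-closing metathesis joins the allyl and methallyl termini, which sit trans on the cyclopentane, into the trans-fused seven-membered ring with the trisubstituted C8=C9 alkene, and no stereocentre is touched.

Step 6
Reactants: 9 jaeschkeanadiol
Product: 10 8α,9α-epoxy-trans-daucane-4β,6α-diol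
Conditions: VO(acac)2 (5 mol %), t-BuOOH, CH2Cl2, 0 °C to rt
Reagents that add atoms: tert-butyl hydroperoxide, CC(C)(C)OO
Why: Sharpless vanadium-catalysed epoxidation is delivered by the homoallylic 6α-hydroxyl through its vanadate ester, so oxygen enters C8=C9 from the α face (sets C8 and C9).

Step 7
Reactants: 10 8α,9α-epoxy-trans-daucane-4β,6α-diol
Product: 13 trans-dauc-9-ene-4β,6α,8α-triol, via hydroxy selenide 11 (not isolated), via selenoxide 12 (not isolated)
Conditions: (PhSe)2, NaBH4, EtOH, 78 °C; then THF, 30% H2O2, pyridine, 0 °C to rt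
Reagents that add atoms: none
Why: Sharpless–Lauer epoxide-to-allylic-alcohol transposition, in which benzeneselenolate opens the oxirane by SN2 attack at the less substituted C9 (the C8–O bond is kept as the 8α tertiary alcohol) and the selenoxide syn-elimination can only take a C10 hydrogen, giving C9=C10.

Step 8
Reactants: 13 trans-dauc-9-ene-4β,6α,8α-triol; 14 angelic acid
Product: 16 6α-angeloyloxy-trans-dauc-9-ene-4β,8α-diol, via mixed anhydride 15 (not isolated)
Conditions: 14, 2,4,6-trichlorobenzoyl chloride, Et3N, PhMe, rt; then 13, 80 °C (no DMAP)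
Reagents that add atoms: none
Why: Yamaguchi-type mixed-anhydride esterification acylates the only secondary hydroxyl (both tertiary alcohols are inert), the DMAP-free protocol keeps the Z geometry of the angelate, and no stereocentre is touched.

Step 9
Reactants: 16 6α-angeloyloxy-trans-dauc-9-ene-4β,8α-diol
Product: 18 target, via transposed allylic alcohol 17 (not isolated)
Conditions: VO(OSiPh3)3 (10 mol %), 4 Å MS, PhMe, 60 °C; then 0 °C, t-BuOOH (1.3 equiv)
Reagents that add atoms: tert-butyl hydroperoxide, CC(C)(C)OO
Why: Proposed new method: one oxovanadium catalyst makes both C–O bond sets in sequence — the tertiary allyl vanadate of 16 undergoes a [3,3] oxo shift that is necessarily suprafacial on the ring, so the oxygen function moves from C8α to C10α and the more stable trisubstituted C8=C9 alkene returns (sets C10), and after t-BuOOH is added the same pentavalent vanadium centre, now bound to the 10α alkoxide, delivers oxygen syn to the α face of C8=C9 (sets C8 and C9); the closest known reactions are the vanadate- or perrhenate-catalysed 1,3-transposition of allylic alcohols and the Sharpless VO(acac)2/t-BuOOH epoxidation of allylic alcohols.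

## Compound list

1 | 3-ethoxycyclopent-2-en-1-one | CCOC1=CC(=O)CC1 | starting material
2 | 3-ethoxy-1-(prop-2-en-1-yl)cyclopent-2-en-1-ol (racemic, formed as its magnesium alkoxide) | CCOC1=CC(O)(CC=C)CC1 | intermediate
3 | 3-(prop-2-en-1-yl)cyclopent-2-en-1-one | O=C1C=C(CC=C)CC1 | intermediate
4 | 3-methylbut-3-en-1-ol | CC(=C)CCO | starting material
5 | 3-methylbut-3-enal | CC(=C)CC=O | intermediate
6 | dimethylaluminium (3R)-3-methyl-3-(prop-2-en-1-yl)cyclopent-1-en-1-olate | C[Al](C)OC1=C[C@@](C)(CC=C)CC1 | intermediate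
7 | (2S,3R)-2-[(1S)-1-hydroxy-3-methylbut-3-en-1-yl]-3-methyl-3-(prop-2-en-1-yl)cyclopentan-1-one | O[C@@H](CC(C)=C)[C@H]1C(=O)CC[C@]1(C)CC=C | intermediate
8 | (1R,2S,3R)-2-[(1S)-1-hydroxy-3-methylbut-3-en-1-yl]-3-methyl-1-(propan-2-yl)-3-(prop-2-en-1-yl)cyclopentan-1-ol | O[C@@H](CC(C)=C)[C@H]1[C@](O)(C(C)C)CC[C@]1(C)CC=C | intermediate
9 | jaeschkeanadiol, (3R,3aS,4S,8aR)-6,8a-dimethyl-3-(propan-2-yl)-1,2,3,3a,4,5,8,8a-octahydroazulene-3,4-diol (trans-dauc-8-ene-4β,6α-diol) | O[C@H]1CC(C)=CC[C@@]2(C)CC[C@@](O)(C(C)C)[C@H]12 | intermediate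
10 | 8α,9α-epoxy-trans-daucane-4β,6α-diol | O[C@H]1C[C@@]2(C)O[C@H]2C[C@@]2(C)CC[C@@](O)(C(C)C)[C@H]12 | intermediate
11 | 9β-(phenylselanyl)-trans-daucane-4β,6α,8α-triol | O[C@H]1C[C@@](C)(O)[C@H]([Se]c3ccccc3)C[C@@]2(C)CC[C@@](O)(C(C)C)[C@H]12 | intermediate
12 | 9β-(phenylseleninyl)-trans-daucane-4β,6α,8α-triol | O[C@H]1C[C@@](C)(O)[C@H]([Se](=O)c3ccccc3)C[C@@]2(C)CC[C@@](O)(C(C)C)[C@H]12 | intermediate
13 | trans-dauc-9-ene-4β,6α,8α-triol (8β-methyl) | O[C@H]1C[C@@](C)(O)C=C[C@@]2(C)CC[C@@](O)(C(C)C)[C@H]12 | intermediate
14 | angelic acid, (Z)-2-methylbut-2-enoic acid | C/C=C(/C)C(=O)O | starting material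
15 | (Z)-2-methylbut-2-enoic 2,4,6-trichlorobenzoic anhydride | C/C=C(/C)C(=O)OC(=O)c1c(Cl)cc(Cl)cc1Cl | intermediate
16 | 6α-angeloyloxy-trans-dauc-9-ene-4β,8α-diol | C/C=C(/C)C(=O)O[C@H]1C[C@@](C)(O)C=C[C@@]2(C)CC[C@@](O)(C(C)C)[C@H]12 | intermediate
17 | 6α-angeloyloxy-trans-dauc-8-ene-4β,10α-diol | C/C=C(/C)C(=O)O[C@H]1CC(C)=C[C@@H](O)[C@@]2(C)CC[C@@](O)(C(C)C)[C@H]12 | intermediate
18 | 6α-angeloyloxy-8α,9α-epoxy-trans-daucane-4β,10α-diol | C/C=C(/C)C(=O)O[C@H]1C[C@@]2(C)O[C@H]2[C@@H](O)[C@@]2(C)CC[C@@](O)(C(C)C)[C@H]12 | target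

## Step count and risks

Total: 9 steps. Longest linear sequence: 8 steps (steps 1 and 3–9 from 1); step 2 is a one-step side branch.

Steps most likely to fail:

**Step 3 (one-pot conjugate methylation/aldol).** Three stereocentres are set at once, the facial bias of allyl against methyl at C5 is moderate, and the aluminium enolate may react sluggishly with the enolisable aldehyde. Fallback, from 3 back to 7: the copper-catalysed Me3Al addition is run as in step 3 but quenched with Et3SiOTf, and the silyl enol ether F1 is isolated. MeLi (THF, 0 °C) then releases the lithium enolate F2, which is cooled to −78 °C and treated with MgBr2·OEt2 and 5. This separates the conjugate addition from a closed-transition-state lithium/magnesium aldol and returns to the route at 7.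

**Step 4 (isopropyl addition to the hindered β-hydroxy ketone).** Enolisation, hydride transfer from the isopropyl reagent or retro-aldol may compete. Fallback, from 7 back to 9: the order of ring closure and addition is reversed. Ring-closing metathesis of 7 (second-generation Grubbs catalyst, CH2Cl2, 40 °C) gives the bicyclic hydroxy ketone F3. Its rigid trans-fused frame is then attacked by iPrLi/CeCl3 (THF, −78 °C) from the α face, opposite the angular methyl, which gives 9 directly.

**Step 9 (the proposed vanadium relay).** The tertiary allylic alcohol may dehydrate, or untransposed 16 may be epoxidised before it isomerises. Fallback with known chemistry, from 16 back to 17: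
- Babler–Dauben oxidative transposition with pyridinium chlorochromate (CH2Cl2, rt) gives the enone F4.
- Reduction with (S)-2-methyl-CBS-oxazaborolidine and catecholborane (PhMe, −78 °C; the quaternary C1 side acts as the large group) gives the 10α-alcohol 17.
- 17 is then epoxidised to 18 under standard VO(acac)2/t-BuOOH conditions, which is the known second half of step 9.

## Further compounds

F1 | step 3 | triethyl{[(3R)-3-methyl-3-(prop-2-en-1-yl)cyclopent-1-en-1-yl]oxy}silane | CC[Si](CC)(CC)OC1=C[C@@](C)(CC=C)CC1
F2 | step 3 | lithium (3R)-3-methyl-3-(prop-2-en-1-yl)cyclopent-1-en-1-olate | [Li]OC1=C[C@@](C)(CC=C)CC1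
F3 | step 4 | (3aS,4S,8aR)-4-hydroxy-6,8a-dimethyl-2,3a,4,5,8,8a-hexahydroazulen-3(1H)-one | O[C@H]1CC(C)=CC[C@@]2(C)CCC(=O)[C@H]12
F4 | step 9 | 6α-angeloyloxy-4β-hydroxy-trans-dauc-8-en-10-one | C/C=C(/C)C(=O)O[C@H]1CC(C)=CC(=O)[C@@]2(C)CC[C@@](O)(C(C)C)[C@H]12
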